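What will the ratio r of other capture product to target read in this flask, early, in the middle and late?

- spring: substrate 1 M; first nucleophile 1.5 equiv; second nucleophile 0.70 equiv; the very flask that is asked about, followed so far
- flask: substrate 1.0 M; first nucleophile 1.50 equiv; second nucleophile 0.700 equiv; time 3.0 h

- spring (time / min: other capture product / %, target / %, substrate / %): 6.00: 4.7, 2.1, 92.1; 8.00: 6.5, 2.7, 89.8; 12.0: 8.8, 4.0, 84.0; 20.0: 12.9, 6.1, 76.3; 30.0: 17.7, 8.2, 65.7; 50.0: 23.9, 11.2, 52.0; 80.0: 30.1, 13.9, 36.4

(each reading ± 0.5 percentage points)

* ratio of other capture product to target at 80 s
* ratio of other capture product to target at 15 min
* ratio of other capture product to target at 3.0 h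



Two chemists read these peaks, and both assume that substrate feeds a short-lived intermediate, which first nucleophile captures to target and second nucleophile captures to other capture product. They share one quantity, the selectivity factor S: the capture rate constant of second nucleophile over that of first, reckoned as r times the charged ratio of first to second nucleophile, here 4.63 from the reading at 30.0 min.

The second chemist argues from S. It stands above one, so second nucleophile is taken faster. The reading at 80.0 min puts the other capture product at 43.0% of that nucleophile's charge. Scaling the charged ratio by what remains, and leaving first nucleophile at its charge, new product should now form at r = 1.23, so she expects r to sag by 3.0 h.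

The first chemist answers from the readings. They give r = 2.24 at 6.00 min and 2.17 at 80.0 min, and the product added between the last two readings has r = 2.30, which is above her rival's figure, though it is a loose difference of small peaks. She expects r to stay flat, and I would commit to that, near 2.16 at each asked time.

The forecast takes the flat side with 2.15, 2.15 and 2.15 (ranges 1.9 to 2.5, 2.02 to 2.3, 1.9 to 2.45), on its own ground that “the two nucleophiles deplete proportionally”, which differs from the S reckoned here.

The flask gives 2.14 at 80 s, 2.15 at 15 min and 2.20 at 3.0 h.

    substrate ⇌ intermediate (K = 0.00110, k = 0.330 min⁻¹)
    substrate + target → side product A (k = 0.00940 M⁻¹ min⁻¹)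
    intermediate → side product B (k = 0.0900 min⁻¹)
    first nucleophile + intermediate → target (k = 2.40 M⁻¹ min⁻¹)
    second nucleophile + intermediate → other capture product (k = 11.0 M⁻¹ min⁻¹)
    intermediate → decomposed reagent (k = 2.30 min⁻¹)

The depletion the second chemist argued from is real, though it is only a part of the story: with second nucleophile held at its charge, r at 3.0 h reads 3.08 against 2.20. The reaction of substrate + target to side product A and the back reaction of intermediate to substrate, acting together, pull r the other way: at 3.0 h r reads 1.57 in the run without the former and 1.50 in the run without the latter, and those runs are the second chemist's region.

For the neighbour flask with 0.280 equiv of second nucleophile, S gives r = 0.863. That flask computes to 0.856 at 80 s and 0.887 at 3.0 h.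

The readings were generated by integration on assumed constants.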